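Keep the books in substrate, in percent of its charge, as the readings are.

the same everywhere: partner 22.8 mM

|  | substrate | capture agent | remark | time |
|---|---|---|---|---|
| ochre | 15 mM (in portions, 4) | 24 mM | run made earlier; portions every 2.5 h |  |
| teal | 61 mM (in portions, 4) | 24 mM | run made earlier; portions every 2.5 h |  |
| eta | 12 mM (in portions, 4) | 24.0 mM | the portions of substrate follow each other after 2.5 h, the first at the start | 50 h |
| zeta | 25 mM (in portions, 4) | 24.0 mM | the portions of substrate follow each other after 2.5 h, the first at the start | 50 h |
| epsilon | 50 mM (in portions, 4) | 24.0 mM | the portions of substrate follow each other after 2.5 h, the first at the start | 50 h |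

| run | time / h | target / % | substrate / % |
|---|---|---|---|
| ochre | 2.00 | 0.5 | 17.2 |
| ochre | 5.00 | 1.5 | 25.7 |
| ochre | 10.0 | 4.9 | 32.7 |
| ochre | 15.0 | 8.5 | 10.5 |
| ochre | 20.0 | 11.5 | 3.9 |
| ochre | 30.0 | 12.9 | 0.8 |
| ochre | 40.0 | 14.9 | 0 |
| teal | 3.00 | 0.4 | 35.5 |
| teal | 4.00 | 0.5 | 29.0 |
| teal | 6.00 | 2.5 | 36.9 |
| teal | 10.0 | 4.5 | 26.3 |
| teal | 15.0 | 8.2 | 6.7 |
| teal | 25.0 | 10.3 | 1.2 |
| teal | 40.0 | 11.0 | 0 |

(each reading ± 0.5 percentage points)

- percentages count the substrate that a species holds: one side product counts as two
- target is meant together with its crystals
- solid, in amounts per volume of the solution: crystals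
- on the list of suspects stand: substrate <-> intermediate A; substrate -> intermediate B; intermediate A -> target; partner + intermediate B <-> intermediate C; capture agent + intermediate A -> trapped intermediate; crystals <-> target; substrate + intermediate B -> side product
- "hardly changes" means that all values lie within two and a half points (for a concentration: within two and a half percent of the largest)

1. amount of target at the end, in percent of the substrate charged for eta, zeta, epsilon, in this order
2. how that number moves from the first to the last of them (rises, then falls / falls all the way / falls, then rises / rises all the way / hardly changes)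

1. Opening entry: ochre charges 15 mM of substrate, less than its 22.8 mM of partner and its 24 mM of capture agent, so in ochre substrate is the limiting reagent by charge, and c(substrate) is the account we open. Teal charges 61 mM.

2. Substrate account: after 40.0 h it reads 0% in ochre and 0% in teal, so within the scatter the charge has left this entry in both runs.

3. Target account: at that time ochre reads 14.9% and teal 11.0%.

4. Unread account: the remainder, 85.1% in ochre and 89.0% in teal, sits in species that were not read. The suspects are the intermediates, trapped intermediate and side product.

5. A straight line through these two readings at 40.0 h gives the row its span, 3.2 percentage points: the drop in target share, taken from those readings, from the first flask to the last.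

6. Our line reads 15.2%, 14.1% and 11.9%. Two readings of scatter 0.5 points give the span an error of 0.58 points. "Hardly changes" allows 2.5 points, and the span stands 0.70 points above that. So we commit to a fall, narrowly.

7. The forecast gives 16%, 14% and 11.5%, shape falls all the way: “Interpolating gently, I expect the yield to fall steadily”. Its drop, 4.5 points, is larger than our span.

The flask gives 14.6%, 13.4% and 12.2%, so the shape is hardly changes, not falls all the way; the drop is 2.4 points, less than our span.

    substrate ⇌ intermediate A (K = 2.50, k = 1.10 × 10⁻⁵ s⁻¹)
    substrate → intermediate B (k = 3.80 × 10⁻⁵ s⁻¹)
    intermediate A → target (k = 3.50 × 10⁻⁵ s⁻¹)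
    partner + intermediate B ⇌ intermediate C (K = 250 L mol⁻¹, k = 0.00150 L mol⁻¹ s⁻¹)
    capture agent + intermediate A → trapped intermediate (k = 3.60 × 10⁻⁴ L mol⁻¹ s⁻¹)
    crystals ⇌ target, rate k6*(cs6 - [target]) while solid is left; crystals form when [target] > cs6 (solubility = 13.0 mM, k = 0.00310 s⁻¹)
    substrate + intermediate B → side product (k = 0.00330 L mol⁻¹ s⁻¹)

Along the row, side product at 50.0 h stands at 25.3% in eta and 54.8% in epsilon. Taken down from the 14.6% of eta, the span 3.2 points puts epsilon at 11.4%, where the flask holds 12.2%. Its share for the step to zeta puts zeta at 13.5%, where the flask holds 13.4%.

(The numbers in the tables are calculated with constants of no real substance; the scatter is artificial.)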